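- At early times the ash run looks pseudo-first-order, with nucleophile at 3.08 equivalents. Electrophile falls at 0.0196 s⁻¹ over the first 10.0 s. Between 50.0 s and 80.0 s it falls at only 0.004533 s⁻¹, far slower, so I suppose the nucleophile is fading.

| setting | ash | winter | dawn |
|---|---|---|---|
| electrophile | 13 mM | 20 mM | 20 mM |
| nucleophile | 40 mM | 40.0 mM | 60.0 mM |
| remark | run made earlier |  |  |
| time |  | 6.0 min | 6.0 min |

- ash (time / s: electrophile / %, target / %): 10.0: 82.2, 17.0; 20.0: 73.4, 25.1; 30.0: 65.8, 30.5; 50.0: 58.2, 33.1; 80.0: 50.8, 30.1

(standard deviation of a reading: 0.5 percentage points)

1. part of the electrophile that has reacted at the end, winter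
2. part of the electrophile that has reacted at the end, dawn
3. what raising the concentration of nucleophile from its lowest to its highest value here does to the part of the electrophile that has reacted (changes below 5 percentage points count as none) (it falls / no change / it rises)



- My reckoning carries one reading, the log-time slope, which is the fall of ln[electrophile] per unit of ln(time). Between 20.0 s and 80.0 s of the ash run it reads 0.265.
- Time: I extend the ash run from 80.0 s to 6.0 min along this slope. That leaves 34.1 % of the electrophile, so 65.9 % has reacted in winter.
- Electrophile: the ash run has lost 6.40 mM of electrophile by its last reading, but it has no reading of nucleophile. I therefore have no measure by hand for the step to 20 mM, and I leave it out of my reckoning as an assumption.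
- Nucleophile: I suppose that 60.0 mM in dawn acts like a clock run faster by 1.50. That leaves 30.6 % and gives 69.4 % reacted, a rise of 3.5 percentage points over winter. This is below the margin of 5 points, so I call it no change.
- The forecast differs from me. It proposes “a fast reversible step” and gives 76 % for winter and 86 % for dawn, with the verdict it rises.

    electrophile + nucleophile → acid set free + target (k = 0.610 L mol⁻¹ s⁻¹)
    nucleophile + acid set free ⇌ protonated nucleophile, settled at all times (K = 310 L mol⁻¹)
    acid set free + target → side product (k = 9.40 L mol⁻¹ s⁻¹)
    2 nucleophile → homo dimer (k = 0.580 L mol⁻¹ s⁻¹)

- Winter gives 68.0 % and dawn 76.0 %, a difference of 8 points, so the verdict is it rises, as the forecast said and against my call. At 6.0 min winter keeps 3.5 % of its nucleophile and 32 % of its electrophile. Starting from winter's 40.5 % of electrophile at 3.00 min, the slope gives 33.7 % left at 6.0 min, against the 32 % that stands there.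
- Left until 15 min, winter starts from that 32.0 %, and the slope gives 25.1 % left, so 74.9 % reacted. The computed flask gives 73.9 %, with nucleophile as the limiting reagent at 0.58 % of its charge.

The readings come from a simulation for an exercise, noise included.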